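The meeting opened on the slopes.

the same everywhere: Q 79 mM (held)
- Friday's: L 0.60 M; Z 2 equiv; X 1.1 equiv; temperature −8 °C; run made earlier
- Sunday's: L 0.95 M; Z 2 equiv; X 1.1 equiv; temperature 9 °C; run made earlier
- north-east: L 0.43 M; Z 2.00 equiv; X 1.10 equiv; temperature 0 °C; time 4.0 d
- south-east: L 0.43 M; Z 2.00 equiv; X 1.10 equiv; temperature −15 °C; time 4.0 d
- south: L 0.43 M; Z 2.00 equiv; X 1.10 equiv; temperature 15 °C; time 4.0 d

- Friday's (time / d: E / %): 0.250: 0.5; 0.833: 0.6; 1.25: 0.1; 2.08: 0.5; 3.00: 1.5; 4.00: 2.0; 5.00: 3.1
- Sunday's (time / d: E / %): 0.250: 0; 0.417: 1.2; 0.500: 0.9; 0.833: 3.2; 1.25: 4.8; 2.08: 9.4; 3.00: 12.9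

(standard deviation of a reading: 0.5 percentage points)

- at the start none of D is dissolved
- steps that have been proposed: X + G <-> E; Q <-> D; L + Z -> J; D + J -> G

- the flask with the highest amount of E, in percent of the L charged ("all alike" if they lie within 1.5 percentage points) (north-east / south-east / south / all alike)
- final E, as a percentage of the L charged, in north-east
- final E, as a percentage of the L charged, in south-east
- final E, as a percentage of the L charged, in south

The first speaker noted that the later readings of both runs rise roughly straight. She took the last stretch of each: Friday's gave 0.00890 d⁻¹ and Sunday's 0.0448 d⁻¹, as fractions of the L charged. A second member objected that Friday's rise is 2.6 percentage points with a scatter of 0.5 points on each reading, and that the runs differ in Z as well as in temperature.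

The first speaker answered by dividing each slope by the charged Z, taking E's rate as proportional to Z, and then dividing Sunday's result by Friday's. This gave 3.18 between −8 °C and 9 °C, a reading with time gone from it.

The meeting scaled this reading, on a logarithmic temperature scale, to the gap between 0 °C and 15 °C. The result is the warming factor W, the ratio of E's rate per molar Z in south to that in north-east: 2.77. Both flasks have the same charges and the same 4.0 d, so W is also the expected ratio of their E.

Scaling Sunday's slope to south gave the meeting's own figure of 12.2 %. Dividing by W gave 4.40 % for north-east, so south should stand higher. Nobody applied W to south-east, which is colder than Friday's run, since Friday's reading at 2.08 d was still 0.5 %.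

The forecast gave 3.7 % (2.4 % to 6.5 %) for north-east, 0.6 % (0.1 % to 1.6 %) for south-east, 12 % (7.5 % to 21 %) for south, and south as highest, adding “The order in L is untested”.

The flasks give 5.71 % in north-east, 0.271 % in south-east and 16.2 % in south, so south stands highest.

    X + G ⇌ E (K = 1.60 M⁻¹, k = 1.70 × 10⁻⁴ M⁻¹ s⁻¹, Ea = 72.0 kJ mol⁻¹, ΔH = −26.0 kJ mol⁻¹)
    Q ⇌ D, rate k2*(csat - [D]) (kL = 2.90 × 10⁻⁵ s⁻¹)
    L + Z → J (k = 1.10 × 10⁻⁵ M⁻¹ s⁻¹, Ea = 80.0 kJ mol⁻¹)
    D + J → G (k = 9.90 × 10⁻⁶ M⁻¹ s⁻¹, Ea = 80.0 kJ mol⁻¹)
    (constants at 0 °C)

South over north-east comes to 2.84 against W of 2.77, although south also holds 38.3 % as J and 45.6 % as G at 4.00 d. A neighbouring flask is like south but with 0.26 M of L and the same equivalents, so its Z is lower in the same proportion. W times north-east's E, scaled by that proportion, gives 9.56 %. That neighbouring flask holds more than this, 12.1 % of E, with 33.7 % as J and 54.1 % as G.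

The earlier runs and the new flask are simulated on assumed constants, and the scatter is random.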